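**Retrosynthetic overview**
- The target is reached last by Lewis-acid cleavage of six aryl methyl ethers (four on ring A, two on the 4-hydroxyphenyl groups).
- Feature used: ring A and ring B are each a C2–C3–C4 cinnamate unit, joined C3–C3'. Each carries at C4 (C4') an oxygenated arene that is C-bonded through C4a (C4a') and O-acylated at O1 (O1') by C2 (C2'). Cutting C4–C4a, O1–C2, C4'–C4a' and O1'–C2' leaves 2,3,4,5-tetramethoxyphenol, phloroglucinol and the 8–8' dimer of 4-methoxycinnamic acid, whose carboxyl groups are γ-lactones on the benzylic carbon of the other half.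
- In one flask the single-site phenol goes in first, as its titanium aryloxide, on the rigid bislactone (C4, cis ring A). Phloroglucinol, in excess, then takes the second benzylic cation (C4', trans ring B), and both six-membered lactones close. C3 and C3' are the cis-fused bridgeheads of the bislactone.
- Ring order: the two γ-lactones (oxidative dimerisation of two molecules of the cinnamic acid, then resolution), then ring A and ring B. The phenol comes from 1,2,3,4-tetramethoxybenzene by formylation and Baeyer–Villiger oxidation.

Key step: step 5

Remark on the chemistry: the target SMILES reads as (3S,4R,3'S,4'S), that is 3,4-cis in ring A, 3',4'-trans in ring B and like configuration at C3/C3'. The two 4-hydroxyphenyl groups are carried as methyl ethers so that the key step contains no free phenol other than the two nucleophiles.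

**Step 1**
Reactants: 1 (E)-4-methoxycinnamic acid (two molecules; the second is entered below)
Product: 2 racemic (1R,2R,5R,6R)-2,6-bis(4-methoxyphenyl)-3,7-dioxabicyclo[3.3.0]octane-4,8-dione (cis-fused; both aryl groups exo)
Conditions: Tl(O2CCF3)3 (0.55 equiv), BF3·OEt2, CF3CO2H/CH2Cl2, 0 °C
Reagents that add atoms: second molecule of 1, (E)-4-methoxycinnamic acid, COc1ccc(/C=C/C(=O)O)cc1
Why: Two molecules of 1 are joined by one-electron oxidation of the anisyl-conjugated alkene with trivalent thallium, which gives a radical cation that dimerises at the carbons α to the carboxyl groups (C8–C8'), and each benzylic cation is then closed 5-exo by the carboxyl group of the other half, a known oxidative dimerisation of 4-alkoxycinnamic acids to such bislactones; only the like dimer can close both rings, so the bridgeheads are cis-fused, and the aryl groups take the less crowded exo positions.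

**Step 2**
Reactants: 2 racemic bislactone
Product: 3 (1R,2R,5R,6R)-2,6-bis(4-methoxyphenyl)-3,7-dioxabicyclo[3.3.0]octane-4,8-dione
Conditions: preparative HPLC, amylose tris(3,5-dimethylphenylcarbamate) phase, heptane/i-PrOH
Reagents that add atoms: none
Why: Resolution of a racemate on a chiral stationary phase, which should separate the rigid C2-symmetric enantiomers well; the (1R,2R,5R,6R) isomer, whose bridgeheads become C3 and C3', is kept and its configuration is to be confirmed by X-ray or ECD.

**Step 3**
Reactants: 4 1,2,3,4-tetramethoxybenzene
Product: 5 2,3,4,5-tetramethoxybenzaldehyde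
Conditions: Cl2CHOMe, TiCl4, CH2Cl2, 0 °C; then H2O
Reagents that add atoms: dichloromethyl methyl ether, COC(Cl)Cl; water, O
Why: Rieche formylation (electrophilic aromatic substitution by the TiCl4-activated chloromethyl oxocarbenium ion) at one of the two equivalent free positions, each ortho to one methoxy group and para to another, so only one regioisomer can form.

**Step 4**
Reactants: 5 2,3,4,5-tetramethoxybenzaldehyde
Product: 7 2,3,4,5-tetramethoxyphenol, via aryl formate 6 (not isolated)
Conditions: mCPBA, CH2Cl2, 0 °C → rt; then HCl (cat.), MeOH, rt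
Reagents that add atoms: mCPBA, OOC(=O)c1cccc(Cl)c1
Why: Baeyer–Villiger (Dakin-type) oxidation in which the electron-rich aryl group migrates to oxygen to give formate 6, which acid methanolysis cleaves to the phenol.

**Step 5**
Reactants: 3 (1R,2R,5R,6R)-bislactone; 7 2,3,4,5-tetramethoxyphenol; 8 phloroglucinol
Product: 11 (3S,4R)-3-[(3S,4S)-5,7-dihydroxy-4-(4-methoxyphenyl)-2-oxo-3,4-dihydro-2H-chromen-3-yl]-5,6,7,8-tetramethoxy-4-(4-methoxyphenyl)-3,4-dihydro-2H-chromen-2-one, via lactone acid 9 (not isolated), via seco diacid 10 (not isolated)
Conditions: 7 + TiCl4 (1.05 equiv each), CH2Cl2, −78 °C, Ar sparge; add 3, −78 → −30 °C; then 8 (5 equiv), CF3SO3H (0.1 equiv), (CF3)2CHOH/CH2Cl2, −20 → 20 °C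
Reagents that add atoms: none
Why: Proposed new method: TiCl3(OAr) made from 7 binds a lactone carbonyl of the strained bislactone 3 and ionises one benzylic C–O bond to a p-anisyl cation held in a contact ion pair by a titanium carboxylate that still carries the aryloxide, whose single free ortho carbon bonds to the cation (C4–C4a) from the face the oxygen has just left to give 9; in HFIP with CF3SO3H the remaining benzylic lactone C–O bond of 9 ionises to a solvent-separated cation that excess phloroglucinol captures through carbon (C4'–C4a') to give 10, and the ortho hydroxyl of each new arene then acylates on the carboxyl of its own half (O1–C2 and O1'–C2') with loss of two molecules of water. The closest known reactions are the ortho-specific C-alkylation of titanium and magnesium phenoxides by electrophiles bound to the same metal, the acid-mediated C-benzylation of phloroglucinol by p-alkoxybenzylic alcohols and esters, and the condensation of phenols with cinnamic acids to 4-aryl-3,4-dihydrocoumarins. Ring A and ring B each close by 6-exo-trig lactonisation of a phenol oxygen on a free carboxylic acid once the C–C bond is in place. C4 is set with retention by delivery of the arene from the metal on the departing carboxylate, which places the aryl group cis to C3' on ring A, whereas C4' is set with inversion because the free cation keeps its C3'–H in the plane of the anisyl ring (A1,3 strain) and is attacked on the side of its own small carboxyl group, away from the branched ring A carbon and the departed acid, which gives the trans ring B. The step needs opposite facial sense at the two benzylic carbons, one arene per carbon and intact C3 and C3': the first is secured by doing the templated arylation on the rigid bislactone, where the only carboxylate present is the leaving group, the second by the single free carbon of 7, the slower ionisation of the unstrained monolactone 9 and the excess of 8, and the third by the in-plane C–H bonds of both cations, which cannot align with the empty orbital for elimination. C3 and C3' themselves are the bridgehead carbons of 3 and are not touched.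

**Step 6**
Reactants: 11 hexamethyl ether
Product: 12 (3S,4R)-3-[(3S,4S)-5,7-dihydroxy-4-(4-hydroxyphenyl)-2-oxo-3,4-dihydro-2H-chromen-3-yl]-5,6,7,8-tetrahydroxy-4-(4-hydroxyphenyl)-3,4-dihydro-2H-chromen-2-one (CNP0064734.2)
Conditions: BBr3 (15 equiv), CH2Cl2, −78 → 0 °C; then degassed H2O, Ar
Reagents that add atoms: none
Why: BBr3 O-demethylation, in which boron binds each methoxy oxygen and bromide removes the methyl group; the aryl lactones and the four stereocentres should survive the cold, non-basic medium, and the degassed acidic work-up protects the air-sensitive pentaoxygenated ring A.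

**Compound list**
1 | (E)-4-methoxycinnamic acid | COc1ccc(/C=C/C(=O)O)cc1 | starting material
2 | racemic (1R,2R,5R,6R)-2,6-bis(4-methoxyphenyl)-3,7-dioxabicyclo[3.3.0]octane-4,8-dione (both enantiomers written) | O=C1O[C@@H](c3ccc(OC)cc3)[C@H]2[C@@H]1[C@H](c1ccc(OC)cc1)OC2=O.O=C1O[C@H](c3ccc(OC)cc3)[C@@H]2[C@H]1[C@@H](c1ccc(OC)cc1)OC2=O | intermediate
3 | (1R,2R,5R,6R)-2,6-bis(4-methoxyphenyl)-3,7-dioxabicyclo[3.3.0]octane-4,8-dione | O=C1O[C@@H](c3ccc(OC)cc3)[C@H]2[C@@H]1[C@H](c1ccc(OC)cc1)OC2=O | intermediate
4 | 1,2,3,4-tetramethoxybenzene | COc1ccc(OC)c(OC)c1OC | starting material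
5 | 2,3,4,5-tetramethoxybenzaldehyde | O=Cc1cc(OC)c(OC)c(OC)c1OC | intermediate
6 | 2,3,4,5-tetramethoxyphenyl formate (not isolated) | O=COc1cc(OC)c(OC)c(OC)c1OC | intermediate
7 | 2,3,4,5-tetramethoxyphenol | Oc1cc(OC)c(OC)c(OC)c1OC | intermediate
8 | phloroglucinol | Oc1cc(O)cc(O)c1 | starting material
9 | (2R,3R,4S)-4-[(R)-(2-hydroxy-3,4,5,6-tetramethoxyphenyl)(4-methoxyphenyl)methyl]-2-(4-methoxyphenyl)-5-oxooxolane-3-carboxylic acid (not isolated; titanium-bound in the flask) | OC(=O)[C@H]1[C@H](c2ccc(OC)cc2)OC(=O)[C@H]1[C@H](c1ccc(OC)cc1)c1c(O)c(OC)c(OC)c(OC)c1OC | intermediate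
10 | (2S,3S)-2-[(R)-(2-hydroxy-3,4,5,6-tetramethoxyphenyl)(4-methoxyphenyl)methyl]-3-[(S)-(4-methoxyphenyl)(2,4,6-trihydroxyphenyl)methyl]butanedioic acid (not isolated) | OC(=O)[C@@H]([C@@H](c1ccc(OC)cc1)c1c(O)cc(O)cc1O)[C@@H](C(=O)O)[C@H](c1ccc(OC)cc1)c1c(O)c(OC)c(OC)c(OC)c1OC | intermediate
11 | (3S,4R)-3-[(3S,4S)-5,7-dihydroxy-4-(4-methoxyphenyl)-2-oxo-3,4-dihydro-2H-chromen-3-yl]-5,6,7,8-tetramethoxy-4-(4-methoxyphenyl)-3,4-dihydro-2H-chromen-2-one | O=C1Oc2c(OC)c(OC)c(OC)c(OC)c2[C@@H](c2ccc(OC)cc2)[C@H]1[C@H]1C(=O)Oc2cc(O)cc(O)c2[C@@H]1c1ccc(OC)cc1 | intermediate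
12 | (3S,4R)-3-[(3S,4S)-5,7-dihydroxy-4-(4-hydroxyphenyl)-2-oxo-3,4-dihydro-2H-chromen-3-yl]-5,6,7,8-tetrahydroxy-4-(4-hydroxyphenyl)-3,4-dihydro-2H-chromen-2-one | O=C1Oc2c(O)c(O)c(O)c(O)c2[C@@H](c2ccc(O)cc2)[C@H]1[C@H]1C(=O)Oc2cc(O)cc(O)c2[C@@H]1c1ccc(O)cc1 | target

**Step count**
Total steps: 6. Longest linear sequence: 4 steps (1 → 2 → 3 → 11 → 12; the branch 4 → 5 → 7 → 11 → 12 is equally long).

**Steps most likely to fail**

Step 5. Three processes may defeat it:
- The aryloxide may attack the cation from outside the ion pair, on the open face, which gives poor facial selectivity at C4.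
- The cation may lose the C3 proton to an α-benzylidene lactone before the C–C bond forms.
- The first arylation may reverse under the acid of the second stage.

The fallback uses known proton-catalysed Friedel–Crafts benzylations with the arenes in the opposite order; it sets out from 3 and returns at 11. Compound 3 is treated with phloroglucinol 8 (1.2 equiv) and CF3SO3H (5 mol %) in HFIP at 0 °C. This opens one lactone from the unhindered face, as ring B needs, and gives after isolation the lactone acid (2R,3R,4S)-2-(4-methoxyphenyl)-4-[(S)-(4-methoxyphenyl)(2,4,6-trihydroxyphenyl)methyl]-5-oxooxolane-3-carboxylic acid F1. F1 is then warmed with 7 (3 equiv) and the same acid in HFIP, which ionises the second lactone, C-benzylates 7 at its free carbon and closes both six-membered lactones to 11. In this order nothing steers the phenol to the cis face of the open-chain cation; by the same A1,3 reasoning the trans ring A epimer is expected to predominate, so 11 would have to be separated from its C4 epimer by chromatography, probably as the minor isomer.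

Step 6. The pentaoxygenated ring A may be oxidised by air during isolation of the free polyphenol, and long exposure to the Lewis acid may epimerise the cis ring at C3. The fallback changes the isolation from the free phenol to a protected derivative; it sets out from 11 and returns at 12. After the BBr3 treatment the crude product is not isolated but acetylated under argon (Ac2O, pyridine, 0 °C) to the octaacetate of 12 F2, which should be stable to air and silica. Acid methanolysis (HCl generated from AcCl in MeOH, 0 °C → rt, argon) then releases 12. Any lactone opened to a methyl ester is reclosed by evaporation from toluene with a trace of CF3CO2H.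

Step 1. The radical cation may polymerise or be oxidised further, so that little bislactone forms. The fallback is an auxiliary-controlled oxidative enolate coupling that sets out from 1 and returns at 3, so that step 2 is not needed either. Hydrogenation of 1 (H2, Pd/C, EtOAc) gives 3-(4-methoxyphenyl)propanoic acid F3. Its mixed pivalic anhydride (t-BuCOCl, Et3N) acylates lithiated (R)-4-isopropyloxazolidin-2-one to (R)-4-isopropyl-3-[3-(4-methoxyphenyl)propanoyl]oxazolidin-2-one F4. The lithium enolate of F4 (LDA, THF, −78 °C) is coupled oxidatively with TiCl4 or PhI(OAc)2 to the like dimer, the bis-imide of (2S,3S)-2,3-bis(4-methoxybenzyl)butanedioic acid F5; the (R)-auxiliary is chosen because the enolate of the (S)-auxiliary is known to couple to the (R,R)-succinate. LiOH/H2O2 then removes both auxiliaries to give (2S,3S)-2,3-bis(4-methoxybenzyl)butanedioic acid F6. Finally DDQ (2.2 equiv, dioxane, 80 °C) abstracts hydride from each p-methoxybenzylic CH2, and the γ-carboxyl group of the other half closes the ring on each cation, giving 3 with both aryl groups exo.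

**Further compounds**
F1 | step 5 | (2R,3R,4S)-2-(4-methoxyphenyl)-4-[(S)-(4-methoxyphenyl)(2,4,6-trihydroxyphenyl)methyl]-5-oxooxolane-3-carboxylic acid | O=C1O[C@@H](c2ccc(OC)cc2)[C@H](C(=O)O)[C@@H]1[C@@H](c1ccc(OC)cc1)c1c(O)cc(O)cc1O
F2 | step 6 | octaacetate of 12 | O=C1Oc2c(OC(C)=O)c(OC(C)=O)c(OC(C)=O)c(OC(C)=O)c2[C@@H](c2ccc(OC(C)=O)cc2)[C@H]1[C@H]1C(=O)Oc2cc(OC(C)=O)cc(OC(C)=O)c2[C@@H]1c1ccc(OC(C)=O)cc1
F3 | step 1 | 3-(4-methoxyphenyl)propanoic acid | COc1ccc(CCC(=O)O)cc1
F4 | step 1 | (R)-4-isopropyl-3-[3-(4-methoxyphenyl)propanoyl]oxazolidin-2-one | COc1ccc(CCC(=O)N2[C@H](C(C)C)COC2=O)cc1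
F5 | step 1 | (2S,3S)-2,3-bis(4-methoxybenzyl)butanedioyl bis[(R)-4-isopropyloxazolidin-2-one] imide | O=C([C@@H](Cc1ccc(OC)cc1)[C@H](Cc1ccc(OC)cc1)C(=O)N1[C@H](C(C)C)COC1=O)N1[C@H](C(C)C)COC1=O
F6 | step 1 | (2S,3S)-2,3-bis(4-methoxybenzyl)butanedioic acid | OC(=O)[C@@H](Cc1ccc(OC)cc1)[C@H](Cc1ccc(OC)cc1)C(=O)O
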